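(The readings are simulated for substances that don't exist; noise was put on by code.)

the same everywhere: free monomer 1.3 M; initiator 14 mM
- Wednesday's: protic impurity 0.013 M; run made earlier
- east: protic impurity 0.0260 M; time 5.0 d
- north: protic impurity 0.0260 M; time 1.5 d

Wednesday's run (percent of the free monomer charged)

| time / h | monomer in chains / % | free monomer / % |
|---|---|---|
| 6.00 | 25.3 | 73.0 |
| 12.0 | 44.9 | 54.2 |
| 20.0 | 62.3 | 36.4 |
| 25.0 | 70.3 | 28.7 |
| 30.0 | 77.0 | 21.6 |
| 40.0 | 84.9 | 14.0 |

(standard deviation of a reading: 0.5 percentage points)

- which of the two ends with the longer chains by the average number of monomer units in a chain (living and dead chains, two that joined counted as one) ("neither" if they lie within 10%) (east / north / neither)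
- average number of monomer units in a chain (living and dead chains, two that joined counted as one) at the end, east
- average number of monomer units in a chain (living and dead chains, two that joined counted as one) at the end, north

- the average divides the monomer in chains by the number of chains, living and dead together; two radicals that join make one chain
- the earlier runs do not show the number of chains; that part of a forecast is a guess
- no earlier run changes the charge of protic impurity; that part of a forecast is a guess

- A small charge drops out first: east and north hold the same 0.0260 M of protic impurity, so the fraction of the free monomer it takes is taken here as common to both flasks and as cancelling in the ratio of their monomer in chains, and the two differ in time, 5.0 d against 1.5 d.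
- Wednesday's free monomer falls from 73.0% to 14.0% between 6.00 h and 40.0 h without slowing, which reads as a pseudo-first-order constant k of 0.0486 h⁻¹, taken here to hold at the larger impurity charge, which is a guess.
- Average length is monomer in chains divided by the number of chains, so the question turns round: the ratio of monomer in chains, east over north, Q = 1.21, is the crossover chain ratio, the ratio of chain numbers, east over north, above which north ends longer and below which east does, leaving aside the margin of 10%.
- The readings show no chains, so the reckoning here is a guess: a steady k is read as a steady level of growing radicals, whose births balance their deaths (the steady-state approximation), and since each joining pair leaves one dead chain, chains are then taken to pile up in proportion to time.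
- That puts the east-over-north chain ratio at 3.33, greater than Q, so this reckoning has north longer by a factor of about 2.75.
- The forecast differs, naming east with 90 for east and 75 for north, on the ground that “the active centres persist and the system behaves as living”.
- The simulation gives north: the average length is 343 in east and 857 in north, a factor of 2.50 longer in north.

    initiator → 2 initiating radical (k = 7.11 × 10⁻⁷ s⁻¹)
    free monomer + initiating radical → growing radical + monomer in chains (k = 25300 L mol⁻¹ s⁻¹)
    free monomer + growing radical → monomer in chains + growing radical, rate k3*[growing radical]*[free monomer] (k = 3550 L mol⁻¹ s⁻¹)
    2 growing radical → dead chain (k = 6.50 × 10⁸ L mol⁻¹ s⁻¹)
    protic impurity + free monomer → quenched substrate (k = 2.39 × 10⁻⁴ L mol⁻¹ s⁻¹)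

- Dead chains stand at 0.00370 M in east and 0.00123 M in north, a ratio of 3.01, greater than Q, and the gap in length is owed to the difference in time: north carried on to 5.0 d falls from 857 to 343. A neighbour like east but with 0.035 M of initiator has a crossover chain ratio against east of 1.00 and a dead-chain ratio against east of 1.86, above that crossover, so that neighbour ends shorter than east, at 185.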